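**Plan**

- Retrosynthesis: the exocyclic C7=C8 alkene is traced back to a C7 acetate (E1cB). The ring bond C8–C12 is then cut to a furfuryl acetate (retro-Piancatelli). The furan is detached at C8–C9 (furyllithium + aldehyde) and at C12–C13 (furyllithium + allylic bromide), and the acid chain is cut at C3–C4 (Wittig).
- Enabling feature: in the ring C8–C12 the C9 ketone and the C12 tertiary carbinol are 1,4-related across the C10=C11 alkene that carries the C10 chlorine. The ring is therefore a hydrated 2,5-disubstituted 3-chlorofuran whose furfuryl carbon is C8. C4–C8 with O5, O6 and a temporary O7 is C1–C5 of D-xylose.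
- Forward: D-xylose → acyclic tetrakis-TES aldehyde → C1–C3 by Wittig, hydrogenation, oxidation at C8 (10). Separately, 3-bromofuran → 4-chloro-2-octadienylfuran (23). The fragments are joined at C8–C9, TES is exchanged for acetate, the only ring (the cyclopentenone) closes in step 17, and the 7E alkene is formed last.
- Stereochemistry: C5 and C6 are C2 and C3 of D-xylose. C7 (xylose C4) is a temporary stereocentre that steers the conrotation which sets C12, and then leaves as acetate. 14Z/17Z come from cis-semi-hydrogenation of a skipped diyne, and 7E from the E1cB step.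

Key step: step 17

Assumption: prostanoid numbering is used (C1 = ester carbon, C20 = ω-methyl); the C8 epimers of 25–27 are carried together because C8 becomes the cationic terminus and both epimers give the same cation.

**Route**

Step 1
Reactants: 1 D-xylose
Product: 2 D-xylose diethyl dithioacetal
Conditions: EtSH, conc. HCl, 0 °C
Reagents that add atoms: ethanethiol, CCS
Why: Acid-catalysed dithioacetalisation of the aldose opens the hemiacetal to the acyclic form and masks C1 without touching the three carbinol stereocentres.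

Step 2
Reactants: 2 D-xylose diethyl dithioacetal
Product: 3 2,3,4,5-tetrakis-O-(triethylsilyl)-D-xylose diethyl dithioacetal
Conditions: TESCl, imidazole, DMAP (cat.), DMF, rt
Reagents that add atoms: chlorotriethylsilane, CC[Si](Cl)(CC)CC
Why: Exhaustive silylation of the tetraol gives base-stable ethers that can later be removed without acid or hydrogen, which the furan and the skipped diene would not tolerate.

Step 3
Reactants: 3 2,3,4,5-tetrakis-O-(triethylsilyl)-D-xylose diethyl dithioacetal
Product: 4 2,3,4,5-tetrakis-O-(triethylsilyl)-aldehydo-D-xylose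
Conditions: I2, NaHCO3, acetone–H2O, 0 °C
Reagents that add atoms: water, O
Why: Iodine-mediated oxidative hydrolysis of the dithioacetal under bicarbonate buffering should release the aldehyde without cleaving TES ethers or epimerising the α-silyloxy centre.

Step 4
Reactants: 4 2,3,4,5-tetrakis-O-(triethylsilyl)-aldehydo-D-xylose; 5 (2-carboxyethyl)triphenylphosphonium bromide
Product: 8 methyl (3Z,5S,6R,7R)-5,6,7,8-tetrakis(triethylsilyloxy)oct-3-enoate, via carboxylate ylide 6 (not isolated), via free acid 7 (not isolated)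
Conditions: 5, NaHMDS (2 equiv per 5), THF, −78 °C → rt; aq. NaH2PO4; crude acid, TMSCHN2, PhMe–MeOH, 0 °C
Reagents that add atoms: trimethylsilyldiazomethane, C[Si](C)(C)C=[N+]=[N-]
Why: Wittig olefination with the non-stabilised β-carboxylate ylide adds C1–C3 as a β,γ-unsaturated acid that is methylated at once with TMS-diazomethane, and the alkene geometry is irrelevant because the double bond is hydrogenated next.

Step 5
Reactants: 8 methyl (3Z,5S,6R,7R)-5,6,7,8-tetrakis(triethylsilyloxy)oct-3-enoate
Product: 9 methyl (5S,6R,7R)-5,6,7,8-tetrakis(triethylsilyloxy)octanoate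
Conditions: H2 (1 atm), Pt/C, EtOAc, rt
Reagents that add atoms: none
Why: Catalytic hydrogenation saturates the only alkene before any furan or diene is present, and platinum in ethyl acetate should avoid allylic C–O hydrogenolysis and TES solvolysis.

Step 6
Reactants: 9 methyl (5S,6R,7R)-5,6,7,8-tetrakis(triethylsilyloxy)octanoate
Product: 10 methyl (5S,6R,7S)-8-oxo-5,6,7-tris(triethylsilyloxy)octanoate
Conditions: (COCl)2, DMSO, CH2Cl2, −78 → −40 °C; Et3N, −78 → 0 °C
Reagents that add atoms: none
Why: Under Swern conditions a primary TES ether is converted directly into the aldehyde while secondary TES ethers persist, so C8 is unmasked and oxidised in one operation at low temperature without epimerising C7.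

Step 7
Reactants: 11 1-bromopent-2-yne; 12 prop-2-yn-1-ol
Product: 13 octa-2,5-diyn-1-ol
Conditions: CuI, NaI, Cs2CO3, DMF, rt
Reagents that add atoms: none
Why: Copper-mediated coupling of a terminal alkyne with a propargylic bromide is the standard route to skipped diynes and joins C16 to C15 without allene formation.

Step 8
Reactants: 13 octa-2,5-diyn-1-ol
Product: 14 (2Z,5Z)-octa-2,5-dien-1-ol
Conditions: H2 (1 atm), P-2 Ni [Ni(OAc)2, NaBH4], ethylenediamine, EtOH, rt
Reagents that add atoms: none
Why: Cis-selective semi-hydrogenation of both triple bonds on poisoned nickel sets the 14Z and 17Z geometries by syn delivery of hydrogen.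

Step 9
Reactants: 14 (2Z,5Z)-octa-2,5-dien-1-ol
Product: 15 (2Z,5Z)-1-bromoocta-2,5-diene
Conditions: CBr4, PPh3, CH2Cl2, −20 → 0 °C
Reagents that add atoms: carbon tetrabromide, BrC(Br)(Br)Br
Why: Appel bromination converts the primary allylic alcohol into the bromide under neutral conditions, so neither allylic transposition nor Z/E isomerisation is expected.

Step 10
Reactants: 16 3-bromofuran
Product: 18 3-bromo-2-(trimethylsilyl)furan, via 3-bromo-2-lithiofuran 17 (not isolated)
Conditions: LDA, THF, −78 °C; TMSCl, −78 °C → rt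
Reagents that add atoms: chlorotrimethylsilane, C[Si](C)(C)Cl
Why: LDA deprotonates 3-bromofuran at C2, the position flanked by oxygen and bromine, and silylation blocks this site so that the ω-chain can later be placed at the remote α-carbon.

Step 11
Reactants: 18 3-bromo-2-(trimethylsilyl)furan
Product: 20 3-chloro-2-(trimethylsilyl)furan, via 3-lithio-2-(trimethylsilyl)furan 19 (not isolated)
Conditions: n-BuLi, Et2O, −78 °C; C2Cl6, −78 °C → rt
Reagents that add atoms: hexachloroethane, ClC(Cl)(Cl)C(Cl)(Cl)Cl
Why: Bromine–lithium exchange at −78 °C followed by electrophilic chlorination with hexachloroethane replaces bromine by the chlorine that becomes C10–Cl, before any acidic allylic position is present.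

Step 12
Reactants: 20 3-chloro-2-(trimethylsilyl)furan; 15 (2Z,5Z)-1-bromoocta-2,5-diene
Product: 22 [3-chloro-5-[(2Z,5Z)-octa-2,5-dien-1-yl]furan-2-yl]trimethylsilane, via 5-lithiofuran 21 (not isolated)
Conditions: n-BuLi, THF, −78 → −20 °C; 15, −78 → 0 °C
Reagents that add atoms: none
Why: The only remaining furan α-hydrogen is lithiated and the furyllithium is alkylated by the primary allylic bromide in an SN2 reaction, as in the known prenylation of 2-lithiofurans, forming the C12–C13 bond.

Step 13
Reactants: 22 [3-chloro-5-[(2Z,5Z)-octa-2,5-dien-1-yl]furan-2-yl]trimethylsilane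
Product: 23 4-chloro-2-[(2Z,5Z)-octa-2,5-dien-1-yl]furan
Conditions: TBAF, wet THF, 0 °C → rt
Reagents that add atoms: none
Why: Fluoride-induced protodesilylation of the 2-furylsilane is eased by the oxygen and the adjacent chlorine, which stabilise the ipso carbanion, and leaves the diene untouched.

Step 14
Reactants: 23 4-chloro-2-[(2Z,5Z)-octa-2,5-dien-1-yl]furan; 10 methyl (5S,6R,7S)-8-oxo-5,6,7-tris(triethylsilyloxy)octanoate
Product: 25 methyl (5S,6R,7R)-8-{3-chloro-5-[(2Z,5Z)-octa-2,5-dien-1-yl]furan-2-yl}-8-hydroxy-5,6,7-tris(triethylsilyloxy)octanoate (both C8 epimers), via 2-lithiofuran 24 (not isolated)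
Conditions: LDA, THF, −78 °C; 10, −78 °C; aq. NH4Cl
Reagents that add atoms: none
Why: LDA removes the furan hydrogen between oxygen and chlorine (ortho-lithiation as for 3-halofurans), and at −78 °C the furyllithium should add to the α-silyloxy aldehyde much faster than to the methyl ester; the C8 configuration is not controlled and need not be.

Step 15
Reactants: 25 methyl (5S,6R,7R)-8-{3-chloro-5-[(2Z,5Z)-octa-2,5-dien-1-yl]furan-2-yl}-8-hydroxy-5,6,7-tris(triethylsilyloxy)octanoate
Product: 26 methyl (5S,6R,7S)-8-{3-chloro-5-[(2Z,5Z)-octa-2,5-dien-1-yl]furan-2-yl}-5,6,7,8-tetrahydroxyoctanoate (both C8 epimers)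
Conditions: HF·pyridine, pyridine, THF, 0 °C → rt
Reagents that add atoms: none
Why: Pyridine-buffered HF cleaves the three secondary TES ethers under conditions mild enough for the furylcarbinol and the methyl ester, and the tetraol is acetylated at once to forestall δ-lactonisation of the 5-hydroxy ester.

Step 16
Reactants: 26 methyl (5S,6R,7S)-8-{3-chloro-5-[(2Z,5Z)-octa-2,5-dien-1-yl]furan-2-yl}-5,6,7,8-tetrahydroxyoctanoate
Product: 27 methyl (5S,6R,7S)-5,6,7,8-tetraacetoxy-8-{3-chloro-5-[(2Z,5Z)-octa-2,5-dien-1-yl]furan-2-yl}octanoate (both C8 epimers)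
Conditions: Ac2O, pyridine, DMAP (cat.), CH2Cl2, 0 °C → rt
Reagents that add atoms: acetic anhydride, CC(=O)OC(C)=O
Why: Exhaustive acylation installs the two acetates of the target at O5 and O6, the later leaving group at O7 and the ionisable furfuryl ester at O8 in a single operation.

Step 17
Reactants: 27 methyl (5S,6R,7S)-5,6,7,8-tetraacetoxy-8-{3-chloro-5-[(2Z,5Z)-octa-2,5-dien-1-yl]furan-2-yl}octanoate
Product: 28 methyl (5S,6R,7R)-5,6,7-triacetoxy-7-{(1S,5S)-3-chloro-5-hydroxy-5-[(2Z,5Z)-octa-2,5-dien-1-yl]-2-oxocyclopent-3-en-1-yl}heptanoate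
Conditions: Dy(OTf)3 (10 mol %), MeCN–H2O (10:1), 60 °C
Reagents that add atoms: water, O
Why: The lanthanide ionises the furfuryl C8 acetate of either epimer to the same furan-stabilised cation, water adds at the alkyl-bearing furan carbon (future C12), the hemiketal opens to a 1,4-dihydroxypentadienyl cation spanning C8–C12, and thermal conrotatory 4π closure joins C8 to C12, leaving the former furan oxygen as the C9 ketone, the water oxygen as the C12 hydroxyl and chlorine on C10. The closest known reaction is the Piancatelli rearrangement of 5-alkyl-2-furylcarbinols to 4-alkyl-4-hydroxycyclopent-2-enones under mild Lewis acids. The cyclopentenone closes by this Nazarov-type electrocyclisation of the pentadienyl cation, with C8 and C12 as the termini (formally 5-endo). C8 and C12 arise together: with the C7 chain and the C12 hydroxyl both pointing outward in the cation they become trans, and the sense of conrotation should be set by the C7 acetoxy stereocentre, which is expected to place its C–O bond anti to the forming bond at the electrophilic C8 terminus, H7 toward the incoming C12 and the C6 chain toward O9, so that the D-xylo configuration leads to the 12R carbinol of the target. The step needs water capture at the remote α-carbon rather than at C8 and no loss of the tertiary carbinol; the 2,5-substitution pattern directs water to the alkylated carbon, and the quaternary C12 together with the C10 chlorine blocks the usual onward isomerisation of 4-hydroxycyclopentenones.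

Step 18
Reactants: 28 methyl (5S,6R,7R)-5,6,7-triacetoxy-7-{(1S,5S)-3-chloro-5-hydroxy-5-[(2Z,5Z)-octa-2,5-dien-1-yl]-2-oxocyclopent-3-en-1-yl}heptanoate
Product: 29 punaglandin 3
Conditions: DBU, CH2Cl2, −40 → 0 °C
Reagents that add atoms: none
Why: E1cB elimination of the β-acetoxy ketone (deprotonation at C8, the only enolisable α-position, and loss of the C7 acetate rather than the far poorer tertiary hydroxyl) should give the cross-conjugated dienone, with the 7E geometry favoured as in aldol–dehydration routes to 2-alkylidenecyclopentenones, and it erases the C7 and C8 stereocentres.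

**Compound list**

1 | D-xylose | O=C[C@H](O)[C@@H](O)[C@H](O)CO | starting material
2 | D-xylose diethyl dithioacetal | CCSC(SCC)[C@H](O)[C@@H](O)[C@H](O)CO | intermediate
3 | 2,3,4,5-tetrakis-O-(triethylsilyl)-D-xylose diethyl dithioacetal | CCSC(SCC)[C@H](O[Si](CC)(CC)CC)[C@@H](O[Si](CC)(CC)CC)[C@H](O[Si](CC)(CC)CC)CO[Si](CC)(CC)CC | intermediate
4 | 2,3,4,5-tetrakis-O-(triethylsilyl)-aldehydo-D-xylose | O=C[C@H](O[Si](CC)(CC)CC)[C@@H](O[Si](CC)(CC)CC)[C@H](O[Si](CC)(CC)CC)CO[Si](CC)(CC)CC | intermediate
5 | (2-carboxyethyl)triphenylphosphonium bromide | OC(=O)CC[P+](c1ccccc1)(c1ccccc1)c1ccccc1.[Br-] | starting material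
6 | sodium 3-(triphenylphosphoranylidene)propanoate (ylide, not isolated) | [Na+].[O-]C(=O)CC=P(c1ccccc1)(c1ccccc1)c1ccccc1 | intermediate
7 | (3Z,5S,6R,7R)-5,6,7,8-tetrakis(triethylsilyloxy)oct-3-enoic acid (not isolated) | OC(=O)C/C=C\[C@H](O[Si](CC)(CC)CC)[C@@H](O[Si](CC)(CC)CC)[C@H](O[Si](CC)(CC)CC)CO[Si](CC)(CC)CC | intermediate
8 | methyl (3Z,5S,6R,7R)-5,6,7,8-tetrakis(triethylsilyloxy)oct-3-enoate | COC(=O)C/C=C\[C@H](O[Si](CC)(CC)CC)[C@@H](O[Si](CC)(CC)CC)[C@H](O[Si](CC)(CC)CC)CO[Si](CC)(CC)CC | intermediate
9 | methyl (5S,6R,7R)-5,6,7,8-tetrakis(triethylsilyloxy)octanoate | COC(=O)CCC[C@H](O[Si](CC)(CC)CC)[C@@H](O[Si](CC)(CC)CC)[C@H](O[Si](CC)(CC)CC)CO[Si](CC)(CC)CC | intermediate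
10 | methyl (5S,6R,7S)-8-oxo-5,6,7-tris(triethylsilyloxy)octanoate | COC(=O)CCC[C@H](O[Si](CC)(CC)CC)[C@@H](O[Si](CC)(CC)CC)[C@H](O[Si](CC)(CC)CC)C=O | intermediate
11 | 1-bromopent-2-yne | CCC#CCBr | starting material
12 | prop-2-yn-1-ol | C#CCO | starting material
13 | octa-2,5-diyn-1-ol | CCC#CCC#CCO | intermediate
14 | (2Z,5Z)-octa-2,5-dien-1-ol | CC/C=C\C/C=C\CO | intermediate
15 | (2Z,5Z)-1-bromoocta-2,5-diene | CC/C=C\C/C=C\CBr | intermediate
16 | 3-bromofuran | Brc1ccoc1 | starting material
17 | 3-bromo-2-lithiofuran (not isolated) | [Li]c1occc1Br | intermediate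
18 | 3-bromo-2-(trimethylsilyl)furan | C[Si](C)(C)c1occc1Br | intermediate
19 | 3-lithio-2-(trimethylsilyl)furan (not isolated) | [Li]c1ccoc1[Si](C)(C)C | intermediate
20 | 3-chloro-2-(trimethylsilyl)furan | C[Si](C)(C)c1occc1Cl | intermediate
21 | 3-chloro-5-lithio-2-(trimethylsilyl)furan (not isolated) | [Li]c1cc(Cl)c(o1)[Si](C)(C)C | intermediate
22 | [3-chloro-5-[(2Z,5Z)-octa-2,5-dien-1-yl]furan-2-yl]trimethylsilane | CC/C=C\C/C=C\Cc1cc(Cl)c(o1)[Si](C)(C)C | intermediate
23 | 4-chloro-2-[(2Z,5Z)-octa-2,5-dien-1-yl]furan | CC/C=C\C/C=C\Cc1cc(Cl)co1 | intermediate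
24 | 3-chloro-2-lithio-5-[(2Z,5Z)-octa-2,5-dien-1-yl]furan (not isolated) | CC/C=C\C/C=C\Cc1cc(Cl)c([Li])o1 | intermediate
25 | methyl (5S,6R,7R)-8-{3-chloro-5-[(2Z,5Z)-octa-2,5-dien-1-yl]furan-2-yl}-8-hydroxy-5,6,7-tris(triethylsilyloxy)octanoate (both C8 epimers) | CC/C=C\C/C=C\Cc1cc(Cl)c(o1)C(O)[C@@H](O[Si](CC)(CC)CC)[C@H](O[Si](CC)(CC)CC)[C@H](CCCC(=O)OC)O[Si](CC)(CC)CC | intermediate
26 | methyl (5S,6R,7S)-8-{3-chloro-5-[(2Z,5Z)-octa-2,5-dien-1-yl]furan-2-yl}-5,6,7,8-tetrahydroxyoctanoate (both C8 epimers) | CC/C=C\C/C=C\Cc1cc(Cl)c(o1)C(O)[C@@H](O)[C@H](O)[C@H](CCCC(=O)OC)O | intermediate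
27 | methyl (5S,6R,7S)-5,6,7,8-tetraacetoxy-8-{3-chloro-5-[(2Z,5Z)-octa-2,5-dien-1-yl]furan-2-yl}octanoate (both C8 epimers) | CC/C=C\C/C=C\Cc1cc(Cl)c(o1)C(OC(C)=O)[C@@H](OC(C)=O)[C@H](OC(C)=O)[C@H](CCCC(=O)OC)OC(C)=O | intermediate
28 | methyl (5S,6R,7R)-5,6,7-triacetoxy-7-{(1S,5S)-3-chloro-5-hydroxy-5-[(2Z,5Z)-octa-2,5-dien-1-yl]-2-oxocyclopent-3-en-1-yl}heptanoate (7-acetoxy-7,8-dihydropunaglandin 3) | CC/C=C\C/C=C\C[C@@]1(O)C=C(Cl)C(=O)[C@H]1[C@@H](OC(C)=O)[C@H](OC(C)=O)[C@H](CCCC(=O)OC)OC(C)=O | intermediate
29 | punaglandin 3, methyl (5S,6S,7E)-5,6-diacetoxy-7-{(5R)-3-chloro-5-hydroxy-5-[(2Z,5Z)-octa-2,5-dien-1-yl]-2-oxocyclopent-3-en-1-ylidene}heptanoate | CC/C=C\C/C=C\C[C@@]1(O)C=C(Cl)C(=O)/C1=C/[C@H](OC(C)=O)[C@H](CCCC(=O)OC)OC(C)=O | target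

**Step count**

Total: 18 steps. Longest linear sequence: 11 steps (from D-xylose: steps 1–6 and 14–18).

**Steps most likely to fail**

1. Step 17. The cation may be diverted before it cyclises: loss of H7 to an enol acetate, capture by the neighbouring C7 acetate as an acetoxonium ion with ester scrambling, or hydrolysis of acetates in the warm aqueous Lewis acid. The conrotation may also be steered only weakly, or in the wrong sense, by an acetoxy group. The fallback sets out from carbinol 25 and runs the rearrangement one stage earlier on the free furylcarbinol, the classical substrate, with bulkier and non-participating silyl ethers at C5–C7. ZnCl2 in aqueous dioxane at 60–70 °C should convert 25 into the silyl-protected hydroxycyclopentenone methyl (5S,6R,7R)-7-{(1S,5S)-3-chloro-5-hydroxy-5-[(2Z,5Z)-octa-2,5-dien-1-yl]-2-oxocyclopent-3-en-1-yl}-5,6,7-tris(triethylsilyloxy)heptanoate F1. Buffered HF·pyridine would then give the corresponding 5,6,7-triol F2. Ac2O in pyridine would acetylate its three secondary hydroxyls, leaving the tertiary C12 hydroxyl free, and so return to the route at 28.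

2. Step 4. The β-carboxylate ylide can fragment to acrylate and triphenylphosphine before it adds to the hindered aldehyde, and the basic medium can enolise the α-silyloxy aldehyde with loss of configuration at the future C5. The fallback sets out from aldehyde 4. Methylenation with Ph3P=CH2 (THF, −78 → 0 °C), a small and fast ylide, should give (3S,4R,5R)-3,4,5,6-tetrakis(triethylsilyloxy)hex-1-ene F3. Cross-metathesis with excess methyl but-3-enoate (second-generation Ru–NHC benzylidene catalyst, CH2Cl2, 40 °C) would then give methyl (3E,5S,6R,7R)-5,6,7,8-tetrakis(triethylsilyloxy)oct-3-enoate F4. Hydrogenation under the conditions of step 5 returns to the route at 9.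

3. Step 12. The furyllithium may attack the allylic bromide in the SN2′ sense or abstract a proton from the doubly activated methylene groups, which would give transposed, conjugated or E-isomerised dienes. The fallback sets out from 20 and builds the chain by olefination instead of alkylation. After the same lithiation, ethylene oxide should give 2-[4-chloro-5-(trimethylsilyl)furan-2-yl]ethan-1-ol F5. Oxidation with DMP/NaHCO3 gives 2-[4-chloro-5-(trimethylsilyl)furan-2-yl]acetaldehyde F6, which is used at once in a salt-free Wittig reaction with the ylide of (Z)-hex-3-enyltriphenylphosphonium bromide (NaHMDS, THF, −78 °C). This forms the 14Z alkene next to the preformed 17Z alkene and returns to the route at 22, making steps 7–9 unnecessary.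

**Further compounds**

F1 | step 17 | methyl (5S,6R,7R)-7-{(1S,5S)-3-chloro-5-hydroxy-5-[(2Z,5Z)-octa-2,5-dien-1-yl]-2-oxocyclopent-3-en-1-yl}-5,6,7-tris(triethylsilyloxy)heptanoate | CC/C=C\C/C=C\C[C@@]1(O)C=C(Cl)C(=O)[C@H]1[C@@H](O[Si](CC)(CC)CC)[C@H](O[Si](CC)(CC)CC)[C@H](CCCC(=O)OC)O[Si](CC)(CC)CC
F2 | step 17 | methyl (5S,6R,7R)-7-{(1S,5S)-3-chloro-5-hydroxy-5-[(2Z,5Z)-octa-2,5-dien-1-yl]-2-oxocyclopent-3-en-1-yl}-5,6,7-trihydroxyheptanoate | CC/C=C\C/C=C\C[C@@]1(O)C=C(Cl)C(=O)[C@H]1[C@@H](O)[C@H](O)[C@H](CCCC(=O)OC)O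
F3 | step 4 | (3S,4R,5R)-3,4,5,6-tetrakis(triethylsilyloxy)hex-1-ene | C=C[C@H](O[Si](CC)(CC)CC)[C@@H](O[Si](CC)(CC)CC)[C@H](O[Si](CC)(CC)CC)CO[Si](CC)(CC)CC
F4 | step 4 | methyl (3E,5S,6R,7R)-5,6,7,8-tetrakis(triethylsilyloxy)oct-3-enoate | COC(=O)C/C=C/[C@H](O[Si](CC)(CC)CC)[C@@H](O[Si](CC)(CC)CC)[C@H](O[Si](CC)(CC)CC)CO[Si](CC)(CC)CC
F5 | step 12 | 2-[4-chloro-5-(trimethylsilyl)furan-2-yl]ethan-1-ol | OCCc1cc(Cl)c(o1)[Si](C)(C)C
F6 | step 12 | 2-[4-chloro-5-(trimethylsilyl)furan-2-yl]acetaldehyde | O=CCc1cc(Cl)c(o1)[Si](C)(C)C
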